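**Plan**
The core is numbered as 2H-cyclohepta[b]furan-2-one (O1, C2=O, C3=CH2, C3a, C4 to C8, C8a). Retrosynthetic cuts, in order: the crotonoyl C–C bond at C7, the C8 ester C–O bond (epoxide opening), C7–C8 as an alkene (ring-closing metathesis), then C5–C6 and C3a–C4 together, and last the lactone carbonyl (CO insertion).
Enabling feature: the 3-methylidene group of the five-membered lactone is allylic to C3a, and C4H2–C5H(OH)–C6H(CH3) of the seven-membered ring is a homoallylic alcohol once C7 is sp2. A [3,3] shift of a 3-(vinyloxymethyl)butenolide therefore makes C3a–C4, creates the exocyclic methylidene and unveils a C5 aldehyde, which a crotylboronate captures to make C5–C6; C4 and C5 are the vinyl carbons of ethyl vinyl ether.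
Forward order: lactone ring first (steps 1–5), two-carbon insertion and fragment union in one flask (step 10), seven-membered ring by metathesis (step 12), then C7/C8 oxygenation and the side chain.
Stereochemistry: C8a from a catalytic asymmetric alkynylation; C3a from the Claisen shift anti to the C8a vinyl group; C5 from a chiral phosphoric acid; C6 from the boronate geometry; C7 and C8 from a reagent-controlled Sharpless epoxidation and an invertive carboxylate opening; the ester stereocentre from (R)-2-methylbutanoic acid.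

Key step: step 10

Remark: (R)-2-methylbutanoic acid, (E)-1-bromoprop-1-ene, (R,R)-ProPhenol and (S)-TRIP are taken as purchasable; compound 30 is carried as a mixture of epimers at its new carbinol carbon, which step 18 removes.

**Step 1**
Reactants: 1 acrolein; 2 tert-butyldimethyl(prop-2-yn-1-yloxy)silane
Product: 4 (3S)-6-[(tert-butyldimethylsilyl)oxy]hex-1-en-4-yn-3-ol, via alkynyl(methyl)zinc 3 (not isolated)
Conditions: Me2Zn (3 equiv), (R,R)-ProPhenol (10 mol%), Ph3PO (20 mol%), toluene, 0 °C; aq. NH4Cl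
Reagents that add atoms: none
Why: Dinuclear zinc–ProPhenol catalysed alkynylation of an aldehyde should add alkynylzinc 3 to the Re face of acrolein and set the S carbinol centre (the future C8a); the ligand antipode is the one expected to give this sense.

**Step 2**
Reactants: 4 (3S)-6-[(tert-butyldimethylsilyl)oxy]hex-1-en-4-yn-3-ol
Product: 6 (3S,4Z)-6-[(tert-butyldimethylsilyl)oxy]-5-iodohexa-1,4-dien-3-ol, via cyclic alkenylalanate 5 (not isolated)
Conditions: NaAlH2(OCH2CH2OMe)2 (1.5 equiv), THF, 0 °C; then I2, −78 to 0 °C; aq. Rochelle salt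
Reagents that add atoms: iodine, II
Why: Alkoxide-directed trans-hydroalumination of the propargylic alcohol places hydride on the proximal and aluminium on the distal alkyne carbon (alanate 5), and iodinolysis with retention should give the Z iodide with iodine cis to the carbinol carbon.

**Step 3**
Reactants: 6 (3S,4Z)-6-[(tert-butyldimethylsilyl)oxy]-5-iodohexa-1,4-dien-3-ol
Product: 7 (5S)-3-{[(tert-butyldimethylsilyl)oxy]methyl}-5-vinylfuran-2(5H)-one
Conditions: CO (1 atm), PdCl2(PPh3)2 (5 mol%), K2CO3, THF, 25 °C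
Reagents that add atoms: carbon monoxide, [C-]#[O+]
Why: Oxidative addition of zerovalent palladium into the C–I bond, CO insertion and capture of the acylpalladium by the cis hydroxyl (carbonylative lactonisation) should close the butenolide with the stereocentre untouched, solid K2CO3 at room temperature being mild enough to leave the doubly activated γ-hydrogen in place.

**Step 4**
Reactants: 7 (5S)-3-{[(tert-butyldimethylsilyl)oxy]methyl}-5-vinylfuran-2(5H)-one
Product: 8 (5S)-3-(hydroxymethyl)-5-vinylfuran-2(5H)-one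
Conditions: HF·pyridine, THF, 0 °C
Reagents that add atoms: none
Why: Acidic fluoride cleaves the primary silyl ether (desilylation) and avoids the basic fluoride sources that could epimerise or isomerise the 5-vinylbutenolide.

**Step 5**
Reactants: 8 (5S)-3-(hydroxymethyl)-5-vinylfuran-2(5H)-one; 9 ethyl vinyl ether
Product: 10 (5S)-5-vinyl-3-[(vinyloxy)methyl]furan-2(5H)-one
Conditions: 9 as solvent, Hg(OAc)2 (0.2 equiv), 35 °C
Reagents that add atoms: none
Why: Mercury-catalysed transetherification (vinyl transfer from ethyl vinyl ether) should convert the primary allylic alcohol into the allyl vinyl ether under base-free conditions at low temperature.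

**Step 6**
Reactants: 11 (E)-but-2-enal (crotonaldehyde)
Product: 12 (Z)-2-iodobut-2-enal
Conditions: I2, K2CO3, DMAP (0.2 equiv), THF/H2O, 20 °C
Reagents that add atoms: iodine, II
Why: Nucleophile-catalysed α-iodination of an enal (conjugate addition of DMAP, iodination of the enolate, elimination) should give the 2-iodoenal with the methyl group cis to iodine.

**Step 7**
Reactants: 12 (Z)-2-iodobut-2-enal
Product: 13 (Z)-2-iodobut-2-en-1-ol
Conditions: NaBH4, CeCl3·7H2O, MeOH, 0 °C
Reagents that add atoms: none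
Why: Luche reduction gives clean 1,2-reduction of the enal and leaves the vinylic iodide and its geometry intact.

**Step 8**
Reactants: 13 (Z)-2-iodobut-2-en-1-ol
Product: 14 triethyl{[(2Z)-2-iodobut-2-en-1-yl]oxy}silane
Conditions: Et3SiCl, imidazole, CH2Cl2, 0 °C
Reagents that add atoms: chlorotriethylsilane, CC[Si](Cl)(CC)CC
Why: Routine silylation of a primary alcohol; the triethylsilyl group is chosen because it can be removed later beside a tert-butyldimethylsilyl ether.

**Step 9**
Reactants: 14 triethyl{[(2Z)-2-iodobut-2-en-1-yl]oxy}silane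
Product: 17 triethyl({(2E)-2-[(4,4,5,5-tetramethyl-1,3,2-dioxaborolan-2-yl)methyl]but-2-en-1-yl}oxy)silane (methyl group cis to the CH2B carbon), via alkenyllithium 15 (not isolated), via lithium borate complex 16 (not isolated)
Conditions: tBuLi (2.1 equiv), Et2O, −78 °C; then 2-(chloromethyl)-4,4,5,5-tetramethyl-1,3,2-dioxaborolane, −78 to 20 °C
Reagents that add atoms: 2-(chloromethyl)-4,4,5,5-tetramethyl-1,3,2-dioxaborolane, ClCB1OC(C)(C)C(C)(C)O1
Why: Iodine–lithium exchange with retention gives 15, which adds to boron to give borate 16, and 1,2-migration of the alkenyl group with loss of chloride (Matteson-type homologation) should give the allylboronate with its geometry intact.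

**Step 10**
Reactants: 10 (5S)-5-vinyl-3-[(vinyloxy)methyl]furan-2(5H)-one; 17 the allylboronate of step 9
Product: 20 (4R,5S)-4-[(2R,3R)-2-hydroxy-3-methyl-4-{[(triethylsilyl)oxy]methyl}pent-4-en-1-yl]-3-methylidene-5-vinyloxolan-2-one, via aldehyde 18 (not isolated), via O-boryl ether 19 (not isolated)
Conditions: 10, BHT (1 mol%), toluene, 140 °C (sealed tube); cool to −30 °C, add 17 (1.5 equiv), (S)-TRIP [(S)-3,3′-bis(2,4,6-triisopropylphenyl)-1,1′-binaphthyl-2,2′-diyl hydrogen phosphate, 10 mol%], 4 Å MS, −30 to 0 °C; aq. NaHCO3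
Reagents that add atoms: none
Why: Heating 10 triggers a concerted [3,3] sigmatropic (Claisen) shift through a chair-like six-centre array made of the O–CH=CH2 unit and the CH2–C3=C4 unit of the butenolide, which forms the C3a–C4 bond, moves the ring double bond into the exocyclic methylidene position and unveils aldehyde 18; on cooling, boronate 17 adds to 18 through a closed six-membered chair (Zimmerman–Traxler) transition state that the phosphoric acid activates by hydrogen bonding to a boronate oxygen, forming the C5–C6 bond in the same flask. The closest known reaction types are the Claisen rearrangement of 2-carbonyl-substituted allyl vinyl ethers to α-methylene carbonyl compounds and the chiral-phosphoric-acid-catalysed crotylboration of aldehydes with pinacol boronates. No ring is closed in this step: the lactone is already present and the seven-membered ring follows in step 12, for which this step installs both alkene termini. C3a is controlled by the substrate, the vinyl ether reaching the butenolide face anti to the C8a vinyl group (trans lactone); C6 is controlled by the boronate geometry, the methyl group cis to the CH2B carbon sitting axial in the chair and giving the syn relationship; C5 is controlled by the catalyst, (S)-TRIP being the antipode expected to direct attack to the Si face of the aldehyde. The step needs regiospecific allylic transposition in the first stage and chemoselective addition to the aldehyde in the second; the acrylate-type allyl unit (ester carbon on the central allyl carbon) accelerates and channels the [3,3] shift, and an allylboronate does not react with the lactone or the methylidene group. The vinyl group at C8a is a spectator that is kept for step 12.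

**Step 11**
Reactants: 20 the homoallylic alcohol of step 10
Product: 21 (4R,5S)-4-[(2R,3R)-2-[(tert-butyldimethylsilyl)oxy]-3-methyl-4-{[(triethylsilyl)oxy]methyl}pent-4-en-1-yl]-3-methylidene-5-vinyloxolan-2-one
Conditions: TBSOTf, 2,6-lutidine, CH2Cl2, −78 °C
Reagents that add atoms: tert-butyldimethylsilyl trifluoromethanesulfonate, CC(C)(C)[Si](C)(C)OS(=O)(=O)C(F)(F)F
Why: Silyl triflate silylation of the hindered secondary alcohol protects the C5 hydroxyl so that the later C7 aldehyde cannot close to a lactol.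

**Step 12**
Reactants: 21 the bis-silyl ether of step 11
Product: 22 (3aR,5R,6R,8aS)-5-[(tert-butyldimethylsilyl)oxy]-6-methyl-3-methylidene-7-{[(triethylsilyl)oxy]methyl}-3,3a,4,5,6,8a-hexahydro-2H-cyclohepta[b]furan-2-one
Conditions: second-generation Grubbs catalyst (10 mol%), CH2Cl2 (2 mM), 40 °C
Reagents that add atoms: none
Why: Ring-closing olefin metathesis between the vinyl group and the 1,1-disubstituted alkene should close the seven-membered ring as its trisubstituted C7=C8 alkene with loss of ethene, the tetrasubstituted alternative through the methylidene lactone being far slower.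

**Step 13**
Reactants: 22 the cycloheptene of step 12
Product: 23 (3aR,5R,6R,8aS)-5-[(tert-butyldimethylsilyl)oxy]-7-(hydroxymethyl)-6-methyl-3-methylidene-3,3a,4,5,6,8a-hexahydro-2H-cyclohepta[b]furan-2-one
Conditions: PPTS (0.2 equiv), MeOH/CH2Cl2, 0 °C
Reagents that add atoms: none
Why: Mild acidic methanolysis removes the primary triethylsilyl ether selectively and leaves the secondary tert-butyldimethylsilyl ether.

**Step 14**
Reactants: 23 the allylic alcohol of step 13
Product: 24 (3aR,5R,6S,7R,8R,8aR)-5-[(tert-butyldimethylsilyl)oxy]-7,8-epoxy-7-(hydroxymethyl)-6-methyl-3-methylideneoctahydro-2H-cyclohepta[b]furan-2-one (epoxide oxygen cis to the C6 methyl group)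
Conditions: Ti(OiPr)4 (0.3 equiv), D-(−)-diisopropyl tartrate (0.36 equiv), tBuOOH, 4 Å MS, CH2Cl2, −20 °C
Reagents that add atoms: tert-butyl hydroperoxide, CC(C)(C)OO
Why: Sharpless asymmetric epoxidation of the primary allylic alcohol is reagent-controlled, D-(−)-tartrate delivering oxygen to the alkene face cis to the C6 methyl group, which sets C7 and C8 of the epoxide.

**Step 15**
Reactants: 24 the epoxy alcohol of step 14; 25 (R)-2-methylbutanoic acid
Product: 26 (3aR,5R,6S,7R,8S,8aR)-5-[(tert-butyldimethylsilyl)oxy]-7-hydroxy-7-(hydroxymethyl)-6-methyl-3-methylidene-2-oxooctahydro-2H-cyclohepta[b]furan-8-yl (2R)-2-methylbutanoate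
Conditions: Ti(OiPr)4 (1.5 equiv), 25 (3 equiv), CH2Cl2, 20 °C
Reagents that add atoms: none
Why: Ti(OiPr)4-mediated opening of a 2,3-epoxy alcohol by a carboxylic acid takes place at the carbon remote from the hydroxymethyl group (C8) with inversion, which installs the ester trans to the tertiary C7 hydroxyl without activating the α-chiral acid.

**Step 16**
Reactants: 26 the diol ester of step 15
Product: 27 (3aR,5R,6S,7S,8S,8aR)-5-[(tert-butyldimethylsilyl)oxy]-7-formyl-7-hydroxy-6-methyl-3-methylidene-2-oxooctahydro-2H-cyclohepta[b]furan-8-yl (2R)-2-methylbutanoate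
Conditions: Dess–Martin periodinane, CH2Cl2, 0 °C
Reagents that add atoms: none
Why: Dess–Martin oxidation converts the primary alcohol into the aldehyde while the tertiary hydroxyl, the ester and the methylidene lactone are inert.

**Step 17**
Reactants: 27 the α-hydroxy aldehyde of step 16; 28 (E)-1-bromoprop-1-ene
Product: 30 (3aR,5R,6S,7R,8S,8aR)-5-[(tert-butyldimethylsilyl)oxy]-7-hydroxy-7-[(2E)-1-hydroxybut-2-en-1-yl]-6-methyl-3-methylidene-2-oxooctahydro-2H-cyclohepta[b]furan-8-yl (2R)-2-methylbutanoate (both epimers at the side-chain carbinol), via alkenylchromium dichloride 29 (not isolated)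
Conditions: CrCl2 (6 equiv), NiCl2 (2 mol%), 28 (3 equiv), DMSO/DMF, 20 °C
Reagents that add atoms: none
Why: Nozaki–Hiyama–Kishi addition of alkenylchromium 29, formed with retention of the E geometry, is chemoselective for the aldehyde over the lactone and esters; the new carbinol centre is not controlled and is removed in step 18.

**Step 18**
Reactants: 30 the allylic alcohol of step 17
Product: 31 (3aR,5R,6S,7S,8S,8aR)-7-[(2E)-but-2-enoyl]-5-[(tert-butyldimethylsilyl)oxy]-7-hydroxy-6-methyl-3-methylidene-2-oxooctahydro-2H-cyclohepta[b]furan-8-yl (2R)-2-methylbutanoate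
Conditions: Dess–Martin periodinane, CH2Cl2, 20 °C
Reagents that add atoms: none
Why: Dess–Martin oxidation of the secondary allylic alcohol gives the E enone and leaves the tertiary hydroxyl untouched.

**Step 19**
Reactants: 31 the silyl-protected enone of step 18
Product: 32 (3aR,5R,6S,7S,8S,8aR)-7-[(2E)-but-2-enoyl]-5,7-dihydroxy-6-methyl-3-methylidene-2-oxooctahydro-2H-cyclohepta[b]furan-8-yl (2R)-2-methylbutanoate (target)
Conditions: HF·pyridine, THF, 0 to 20 °C
Reagents that add atoms: none
Why: Acidic fluoride removes the secondary silyl ether without touching the esters, the enone or the methylidene lactone.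

**Compound list**
1 | acrolein (prop-2-enal) | C=CC=O | starting material
2 | tert-butyldimethyl(prop-2-yn-1-yloxy)silane | C#CCO[Si](C)(C)C(C)(C)C | starting material
3 | methyl{3-[(tert-butyldimethylsilyl)oxy]prop-1-yn-1-yl}zinc | C[Zn]C#CCO[Si](C)(C)C(C)(C)C | intermediate
4 | (3S)-6-[(tert-butyldimethylsilyl)oxy]hex-1-en-4-yn-3-ol | C=C[C@H](O)C#CCO[Si](C)(C)C(C)(C)C | intermediate
5 | sodium (5S)-2,2-bis(2-methoxyethoxy)-3-{[(tert-butyldimethylsilyl)oxy]methyl}-5-vinyl-2,5-dihydro-1,2-oxaluminol-2-uide (cyclic alkenylalanate) | C=C[C@@H]1O[Al-](OCCOC)(OCCOC)C(CO[Si](C)(C)C(C)(C)C)=C1.[Na+] | intermediate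
6 | (3S,4Z)-6-[(tert-butyldimethylsilyl)oxy]-5-iodohexa-1,4-dien-3-ol | C=C[C@H](O)/C=C(\I)CO[Si](C)(C)C(C)(C)C | intermediate
7 | (5S)-3-{[(tert-butyldimethylsilyl)oxy]methyl}-5-vinylfuran-2(5H)-one | C=C[C@@H]1OC(=O)C(CO[Si](C)(C)C(C)(C)C)=C1 | intermediate
8 | (5S)-3-(hydroxymethyl)-5-vinylfuran-2(5H)-one | C=C[C@@H]1OC(=O)C(CO)=C1 | intermediate
9 | ethyl vinyl ether | C=COCC | starting material
10 | (5S)-5-vinyl-3-[(vinyloxy)methyl]furan-2(5H)-one | C=C[C@@H]1OC(=O)C(COC=C)=C1 | intermediate
11 | (E)-but-2-enal (crotonaldehyde) | C/C=C/C=O | starting material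
12 | (Z)-2-iodobut-2-enal | C/C=C(\I)C=O | intermediate
13 | (Z)-2-iodobut-2-en-1-ol | C/C=C(\I)CO | intermediate
14 | triethyl{[(2Z)-2-iodobut-2-en-1-yl]oxy}silane | C/C=C(\I)CO[Si](CC)(CC)CC | intermediate
15 | (1-{[(triethylsilyl)oxy]methyl}prop-1-en-1-yl)lithium, methyl cis to lithium | C/C=C(\[Li])CO[Si](CC)(CC)CC | intermediate
16 | lithium (chloromethyl)(pinacolato)(1-{[(triethylsilyl)oxy]methyl}prop-1-en-1-yl)borate | C/C=C(\[B-]1(CCl)OC(C)(C)C(C)(C)O1)CO[Si](CC)(CC)CC.[Li+] | intermediate
17 | triethyl({(2E)-2-[(4,4,5,5-tetramethyl-1,3,2-dioxaborolan-2-yl)methyl]but-2-en-1-yl}oxy)silane, methyl cis to CH2B | C/C=C(\CB1OC(C)(C)C(C)(C)O1)CO[Si](CC)(CC)CC | intermediate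
18 | 2-[(2S,3R)-4-methylidene-5-oxo-2-vinyloxolan-3-yl]acetaldehyde | C=C1C(=O)O[C@@H](C=C)[C@@H]1CC=O | intermediate
19 | O-pinacolboryl ether of 20 | C=C1C(=O)O[C@@H](C=C)[C@@H]1C[C@@H](OB2OC(C)(C)C(C)(C)O2)[C@H](C)C(=C)CO[Si](CC)(CC)CC | intermediate
20 | (4R,5S)-4-[(2R,3R)-2-hydroxy-3-methyl-4-{[(triethylsilyl)oxy]methyl}pent-4-en-1-yl]-3-methylidene-5-vinyloxolan-2-one | C=C1C(=O)O[C@@H](C=C)[C@@H]1C[C@@H](O)[C@H](C)C(=C)CO[Si](CC)(CC)CC | intermediate
21 | (4R,5S)-4-[(2R,3R)-2-[(tert-butyldimethylsilyl)oxy]-3-methyl-4-{[(triethylsilyl)oxy]methyl}pent-4-en-1-yl]-3-methylidene-5-vinyloxolan-2-one | C=C1C(=O)O[C@@H](C=C)[C@@H]1C[C@@H](O[Si](C)(C)C(C)(C)C)[C@H](C)C(=C)CO[Si](CC)(CC)CC | intermediate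
22 | (3aR,5R,6R,8aS)-5-[(tert-butyldimethylsilyl)oxy]-6-methyl-3-methylidene-7-{[(triethylsilyl)oxy]methyl}-3,3a,4,5,6,8a-hexahydro-2H-cyclohepta[b]furan-2-one | C=C1C(=O)O[C@@H]2[C@@H]1C[C@@H](O[Si](C)(C)C(C)(C)C)[C@H](C)C(CO[Si](CC)(CC)CC)=C2 | intermediate
23 | (3aR,5R,6R,8aS)-5-[(tert-butyldimethylsilyl)oxy]-7-(hydroxymethyl)-6-methyl-3-methylidene-3,3a,4,5,6,8a-hexahydro-2H-cyclohepta[b]furan-2-one | C=C1C(=O)O[C@@H]2[C@@H]1C[C@@H](O[Si](C)(C)C(C)(C)C)[C@H](C)C(CO)=C2 | intermediate
24 | (3aR,5R,6S,7R,8R,8aR)-5-[(tert-butyldimethylsilyl)oxy]-7,8-epoxy-7-(hydroxymethyl)-6-methyl-3-methylideneoctahydro-2H-cyclohepta[b]furan-2-one | C=C1C(=O)O[C@@H]2[C@@H]1C[C@@H](O[Si](C)(C)C(C)(C)C)[C@H](C)[C@]3(CO)O[C@H]23 | intermediate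
25 | (R)-2-methylbutanoic acid | CC[C@@H](C)C(=O)O | starting material
26 | (3aR,5R,6S,7R,8S,8aR)-5-[(tert-butyldimethylsilyl)oxy]-7-hydroxy-7-(hydroxymethyl)-6-methyl-3-methylidene-2-oxooctahydro-2H-cyclohepta[b]furan-8-yl (2R)-2-methylbutanoate | C=C1C(=O)O[C@@H]2[C@@H]1C[C@@H](O[Si](C)(C)C(C)(C)C)[C@H](C)[C@@](O)(CO)[C@H]2OC(=O)[C@H](C)CC | intermediate
27 | (3aR,5R,6S,7S,8S,8aR)-5-[(tert-butyldimethylsilyl)oxy]-7-formyl-7-hydroxy-6-methyl-3-methylidene-2-oxooctahydro-2H-cyclohepta[b]furan-8-yl (2R)-2-methylbutanoate | C=C1C(=O)O[C@@H]2[C@@H]1C[C@@H](O[Si](C)(C)C(C)(C)C)[C@H](C)[C@@](O)(C=O)[C@H]2OC(=O)[C@H](C)CC | intermediate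
28 | (E)-1-bromoprop-1-ene | C/C=C/Br | starting material
29 | (E)-prop-1-en-1-ylchromium dichloride | C/C=C/[Cr](Cl)Cl | intermediate
30 | (3aR,5R,6S,7R,8S,8aR)-5-[(tert-butyldimethylsilyl)oxy]-7-hydroxy-7-[(2E)-1-hydroxybut-2-en-1-yl]-6-methyl-3-methylidene-2-oxooctahydro-2H-cyclohepta[b]furan-8-yl (2R)-2-methylbutanoate, epimers at the side-chain carbinol | C=C1C(=O)O[C@@H]2[C@@H]1C[C@@H](O[Si](C)(C)C(C)(C)C)[C@H](C)[C@@](O)(C(O)/C=C/C)[C@H]2OC(=O)[C@H](C)CC | intermediate
31 | (3aR,5R,6S,7S,8S,8aR)-7-[(2E)-but-2-enoyl]-5-[(tert-butyldimethylsilyl)oxy]-7-hydroxy-6-methyl-3-methylidene-2-oxooctahydro-2H-cyclohepta[b]furan-8-yl (2R)-2-methylbutanoate | C=C1C(=O)O[C@@H]2[C@@H]1C[C@@H](O[Si](C)(C)C(C)(C)C)[C@H](C)[C@@](O)(C(=O)/C=C/C)[C@H]2OC(=O)[C@H](C)CC | intermediate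
32 | (3aR,5R,6S,7S,8S,8aR)-7-[(2E)-but-2-enoyl]-5,7-dihydroxy-6-methyl-3-methylidene-2-oxooctahydro-2H-cyclohepta[b]furan-8-yl (2R)-2-methylbutanoate | C=C1C(=O)O[C@@H]2[C@@H]1C[C@@H](O)[C@H](C)[C@@](O)(C(=O)/C=C/C)[C@H]2OC(=O)[C@H](C)CC | target

**Step count and risks**
Total step count: 19. Longest linear sequence: 15 steps (steps 1–5 and 10–19); the boronate branch (steps 6–9) joins at step 10.

Steps most likely to fail:

1. Step 10. The crotyl transfer from the hindered, trisubstituted boronate may stall or lose catalyst control over the aldehyde face. The fallback sets out from 10 and comes back at 21. Compound 10 is heated alone and aldehyde 18 is isolated. 1-[(Triethylsilyl)oxy]butan-2-one F1, made from 1-hydroxybutan-2-one and Et3SiCl, is enolised on its ethyl side with diisopinocampheylboron triflate and iPr2NEt (Ipc antipode chosen for Si-face addition), and the Z enolate undergoes a syn-selective boron aldol reaction with 18 to give the β-hydroxy ketone F2. TBSOTf and 2,6-lutidine then give the silyl ether F3, and non-basic Lombardo methylenation of the ketone (Zn, CH2Br2, TiCl4) gives 21.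

2. Step 15. Attack at the secondary epoxide carbon, which lies between the quaternary epoxide carbon and the lactone carbinol, may be slow, so that opening at the tertiary carbon or acyl migration to the primary hydroxyl competes. The fallback sets out from 24 and comes back at 31. The primary alcohol is oxidised first (Dess–Martin periodinane) to the epoxy aldehyde F4, the Nozaki–Hiyama–Kishi addition of 28 gives the epoxy allylic alcohol F5, and a second Dess–Martin oxidation gives the epoxy enone F6. In this α,β-epoxy ketone the α-carbon is quaternary and cannot ionise next to the carbonyl group, so 25 with Cs2CO3 in DMF should open the epoxide at the β-carbon C8 with inversion and give 31 directly.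

3. Step 12. The ruthenium carbene may be diverted into cross-metathesis with, or chelation by, the methylidene lactone, so that ring closure onto the hindered 1,1-disubstituted alkene stalls. The fallback sets out from 21 and comes back at 22. Conjugate addition of dimethylamine masks the methylidene group as the β-amino lactone F7. Metathesis of its camphorsulfonate salt with the second-generation Grubbs catalyst gives, after a NaHCO3 wash, the cycloheptene F8. Methyl iodide gives the ammonium iodide F9, and NaHCO3 eliminates trimethylamine to restore the methylidene lactone 22.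

**Further compounds**
F1 | step 10 | 1-[(triethylsilyl)oxy]butan-2-one | CCC(=O)CO[Si](CC)(CC)CC
F2 | step 10 | (4R,5S)-4-{(2R,3S)-2-hydroxy-3-methyl-4-oxo-5-[(triethylsilyl)oxy]pentyl}-3-methylidene-5-vinyloxolan-2-one | C=C1C(=O)O[C@@H](C=C)[C@@H]1C[C@@H](O)[C@H](C)C(=O)CO[Si](CC)(CC)CC
F3 | step 10 | (4R,5S)-4-{(2R,3S)-2-[(tert-butyldimethylsilyl)oxy]-3-methyl-4-oxo-5-[(triethylsilyl)oxy]pentyl}-3-methylidene-5-vinyloxolan-2-one | C=C1C(=O)O[C@@H](C=C)[C@@H]1C[C@@H](O[Si](C)(C)C(C)(C)C)[C@H](C)C(=O)CO[Si](CC)(CC)CC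
F4 | step 15 | (3aR,5R,6S,7S,8R,8aR)-5-[(tert-butyldimethylsilyl)oxy]-7,8-epoxy-6-methyl-3-methylidene-2-oxooctahydro-2H-cyclohepta[b]furan-7-carbaldehyde | C=C1C(=O)O[C@@H]2[C@@H]1C[C@@H](O[Si](C)(C)C(C)(C)C)[C@H](C)[C@]3(C=O)O[C@H]23
F5 | step 15 | 7-[(2E)-1-hydroxybut-2-en-1-yl] analogue of 24 (7,8-epoxide retained, epimers at the side-chain carbinol) | C=C1C(=O)O[C@@H]2[C@@H]1C[C@@H](O[Si](C)(C)C(C)(C)C)[C@H](C)[C@]3(C(O)/C=C/C)O[C@H]23
F6 | step 15 | (3aR,5R,6S,7S,8R,8aR)-7-[(2E)-but-2-enoyl]-5-[(tert-butyldimethylsilyl)oxy]-7,8-epoxy-6-methyl-3-methylideneoctahydro-2H-cyclohepta[b]furan-2-one | C=C1C(=O)O[C@@H]2[C@@H]1C[C@@H](O[Si](C)(C)C(C)(C)C)[C@H](C)[C@]3(C(=O)/C=C/C)O[C@H]23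
F7 | step 12 | dimethylamine adduct of 21: 3-[(dimethylamino)methyl] lactone, epimers at C3 | CN(C)CC1C(=O)O[C@@H](C=C)[C@@H]1C[C@@H](O[Si](C)(C)C(C)(C)C)[C@H](C)C(=C)CO[Si](CC)(CC)CC
F8 | step 12 | 3-[(dimethylamino)methyl]-3-hydro analogue of 22 | CN(C)CC1C(=O)O[C@@H]2[C@@H]1C[C@@H](O[Si](C)(C)C(C)(C)C)[C@H](C)C(CO[Si](CC)(CC)CC)=C2
F9 | step 12 | trimethylammonium iodide derived from F8 | C[N+](C)(C)CC1C(=O)O[C@@H]2[C@@H]1C[C@@H](O[Si](C)(C)C(C)(C)C)[C@H](C)C(CO[Si](CC)(CC)CC)=C2.[I-]
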